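1. Tuesday's run crawled: 8.3% monomer in chains at 12.0 min, slower than Thursday's 40.8%. Your hunch, that impurity eats initiator, is our reading too.

in all of them: free monomer 1.5 M

| flask | initiator | impurity | remark | time |
|---|---|---|---|---|
| Thursday's | 38 mM | 29 mM | run made earlier |  |
| Tuesday's | 38 mM | 46 mM | run made earlier |  |
| Sunday's | 57 mM | 21 mM | run made earlier |  |
| flask | 38 mM | 21 mM |  | 10 min |

| run | time / min | monomer in chains / % | free monomer / % |
|---|---|---|---|
| Thursday's | 1.00 | 3.4 | 97.6 |
| Thursday's | 3.00 | 13.4 | 85.8 |
| Thursday's | 6.00 | 27.7 | 72.9 |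
| Thursday's | 8.00 | 32.1 | 66.9 |
| Thursday's | 12.0 | 40.8 | 57.8 |
| Tuesday's | 1.00 | 1.3 | 100.7 |
| Tuesday's | 3.00 | 1.4 | 97.8 |
| Tuesday's | 6.00 | 5.0 | 95.3 |
| Tuesday's | 8.00 | 4.2 | 95.9 |
| Tuesday's | 12.0 | 8.3 | 90.5 |
| Sunday's | 2.50 | 34.0 | 66.2 |
| Sunday's | 5.00 | 60.4 | 42.5 |
| Sunday's | 8.00 | 71.0 | 29.0 |
| Sunday's | 10.0 | 74.4 | 22.5 |
| Sunday's | 12.0 | 76.0 | 21.6 |

(scatter of a reading: 1 percentage point)

- the average divides the monomer in chains by the number of chains begun, living and dead together
- the analysis behind the earlier runs scatters by 1 percentage point, standard deviation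
- the earlier runs do not show the number of chains; that part of a forecast is a guess

* average number of monomer units in a chain (chains begun, living or dead) at 10 min
* part of the free monomer that has reacted at 10 min

2. We write the balance of the smaller charge. In the flask, impurity (21 mM) stands below initiator (38 mM), so impurity is the limiting reagent of that consumption. If one impurity takes one initiator, the initiator left to begin chains is E = 17.0 mM, the initiator excess, meaning initiator charged less impurity charged.

3. E is 9.00 mM in Thursday's run, 36.0 mM in Sunday's and −8.00 mM in Tuesday's. The early loss of free monomer reads 0.0511 min⁻¹ in Thursday's and 0.165 min⁻¹ in Sunday's, so of these two runs the one with the larger E reads faster.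

4. The forecast gives dp 44 (30 to 52) and c 53% (47% to 59%), holding that the early rate “scales with initiator minus impurity”.

5. The runs show no chain count, so ours for the flask is a guess: one chain per unit of E. With the forecast's c, our own reckoning gives dp 46.8, higher than the forecast's 44.

6. The flask gives dp 47.9 and c 54.9% at 10 min, from these steps:

    living end + monomer in chains → dead end A (k = 0.00281 M⁻¹ s⁻¹)
    free monomer + initiator → living end + monomer in chains (k = 0.0161 M⁻¹ s⁻¹)
    initiator + impurity → spent initiator B (k = 40.0 M⁻¹ s⁻¹)
    free monomer + living end → monomer in chains + living end, rate k4*[living end]*[free monomer] (k = 0.109 M⁻¹ s⁻¹)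

7. Both values lie inside the forecast's ranges. At 10.0 min the flask holds 0.0210 M of spent initiator B, matching the impurity charged, with impurity at 0% and initiator at 0% of their charges. Dividing its monomer in chains, 54.2% of the charge, by E gives 47.9 units per chain. A neighbour flask with 0.0084 M of impurity has E = 29.6 mM, and its 69.6% monomer in chains over that E gives 35.3, where the average in that neighbour flask is 35.3.

Readings and results are simulated with made-up constants; noise was put on by code.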